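What I wanted was how much product stands in the new flask at the asked time, and how near saturation its coupling partner is then.

| flask | substrate | gas | catalyst | remark | time |
|---|---|---|---|---|---|
| Thursday's | 2 M | 190 mM (held) | 4.5 mM | run made earlier |  |
| flask | 3.0 M | 190 mM (held) | 4.5 mM |  | 50 min |

Thursday's run (percent of the substrate charged): time / min: product / % = 5.00: 3.9; 8.00: 6.8; 12.0: 8.6; 20.0: 15.6; 40.0: 30.9; 60.0: 45.6

(readings scatter by 1 percentage point)

1. the product standing at 50 min, as a percentage of the substrate charged
2. concentration of coupling partner in solution at 50 min, in percent of saturation

- at the start none of the gas is in solution
- coupling partner is what gas becomes in solution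

1. Thursday's last reading gave a mean rate of 15.2 mM/min, and the readings lay near a straight line.

2. I folded this into one number, the reach: the share of the new flask's charge that Thursday's rate turns over in the asked time, 25.3%.

3. The reach is one end. If dissolving of the gas is the rate-limiting step, the partner is used as it arrives, and the amount of product ignores the charge. At the other end the partner stands near saturation and the rate follows the substrate, so the new flask keeps Thursday's share, 38.0%.

4. With supply and use in balance and a rate proportional to substrate and partner, the order in substrate equals the partner's share of saturation. I therefore read the position between the ends as that share.

5. One number was not enough: the reach gives one end, and Thursday's run, with its single charge, showed me no position between the ends. I committed to the middle: 31.7% of product, and a partner at 0.5 of saturation.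

6. My figures stood above the forecast's 25.7% and 10%, which held that “the rate is zero order in substrate”.

7. The flask gave 32.7% and 61.6% of saturation.

    gas ⇌ coupling partner, rate k1*(csat - [coupling partner]) (kL = 0.260 /min)
    substrate + coupling partner + catalyst → product + catalyst, rate k2*[substrate]*[coupling partner]*[catalyst]/(1 + ([substrate]/sat2)) (6.50 M, k = 23.0 /M²/min)

The new flask's position between its ends was 58.3%. The neighbouring flask, with 1.2 M of substrate and the rest of the recipe unchanged, has a reach of 63.3%, and its other end remains 38.0%. Its product came to 46.1%, a position of 68.0%. In that neighbouring flask the coupling partner stood at 0.153 M at 50.0 min, which is 80.4% of saturation.

The data are simulated for an exercise.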